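**Strategy.** The 2H-pyran ring (O1, C2, C3, C4, C4a, C8a) is read as the oxidatively cyclised form of an ortho-solanesyl hydroquinone: the C2′=C3′ olefin of the chain already carries the C2 methyl group and the C40 residue in defined E geometry. An enantioselective Pd(II)-catalysed 6-endo Wacker-type cyclisation lets the phenol oxygen add to the fully substituted olefin carbon, which forms O1–C2 and sets the (R) quaternary ether centre under catalyst control, and β-hydride elimination of a benzylic C4–H installs C3=C4 in the same operation. The precursor, plastoquinol-9 monoacetate, is two steps from 2,3-dimethylhydroquinone and solanesol.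

Key step: step 3

Assumption: the enantiomer of the spiro bis(isoxazoline) ligand i-Pr-SPRIX is chosen so that it delivers the (2R) chromene; the sense of induction is to be established on a 2-geranylphenol model.

Step 1
Reactants: 1 2,3-dimethylbenzene-1,4-diol (2,3-dimethylhydroquinone)
Product: 2 4-hydroxy-2,3-dimethylphenyl acetate
Conditions: Ac2O (1.0 equiv, slow addition), pyridine, THF, 0 °C
Reagents that add atoms: acetic anhydride, CC(=O)OC(C)=O
Why: O-Acetylation (nucleophilic acyl substitution) of a symmetric diol with two equivalent hydroxyls, so only the mono/bis distribution has to be managed by stoichiometry and low temperature, with recovered diol and diacetate recycled.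

Step 2
Reactants: 2 4-hydroxy-2,3-dimethylphenyl acetate; 3 solanesol (all-E nonaprenol)
Product: 4 4-hydroxy-2,3-dimethyl-5-[(all-E)-solanesyl]phenyl acetate (plastoquinol-9 monoacetate, acetate on the oxygen remote from the chain)
Conditions: BF3·OEt2 (0.3 equiv), 1,4-dioxane, 20 °C, Ar, dark, 2 in twofold excess
Reagents that add atoms: none
Why: Friedel–Crafts allylation by the BF3-activated allylic alcohol should occur at the only free position ortho to the activating free hydroxyl (the position next to the acetoxy group is deactivated), and the mild Lewis acid in a donor solvent is expected to keep the 2′E geometry and stop before chromane formation.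

Step 3
Reactants: 4 4-hydroxy-2,3-dimethyl-5-[(all-E)-solanesyl]phenyl acetate
Product: 5 (2R)-2,7,8-trimethyl-2-[(3E,7E,11E,15E,19E,23E,27E)-4,8,12,16,20,24,28,32-octamethyltritriaconta-3,7,11,15,19,23,27,31-octaen-1-yl]-2H-chromen-6-yl acetate
Conditions: Pd(OCOCF3)2 (10 mol%), i-Pr-SPRIX (15 mol%, whichever enantiomer leads to the (2R) chromene), p-benzoquinone (4 equiv), CH2Cl2, 0–25 °C, dark
Reagents that add atoms: none
Why: The cationic Pd(II)–ligand complex binds the phenol oxygen and the nearest olefin (C2′=C3′) of the chain, the oxygen adds to the fully substituted C3′ (future C2) in an oxypalladation that places palladium on C2′ (future C3), and syn β-hydride elimination of a benzylic C1′–H (future C4) releases C3=C4 while benzoquinone returns Pd(0) to Pd(II). The closest known reaction type is the enantioselective Pd(II)/spiro-bis(isoxazoline) Wacker-type oxidative cyclisation of 2-geranylphenols to 2-methyl-2-homoprenyl-2H-chromenes, of which 4 is the higher prenylogue. The pyran ring closes in the 6-endo-trig mode through O1–C2 bond formation. The single new stereocentre, C2, is set under catalyst control: the chiral ligand selects one enantiotopic face of the geometrically defined E-olefin in the oxypalladation, which fixes the methyl group and the chain in the (R) arrangement. The step needs site selectivity among nine trisubstituted olefins, secured by the tethered phenol because only C2′=C3′ can reach a six-membered cyclic transition state, and 6-endo over 5-exo selectivity, favoured by the Markovnikov bias of the trisubstituted olefin and the weakly coordinating trifluoroacetate. β-Hydride elimination has only one direction because C2 is quaternary, and the neutral, acid-free medium should leave the acetate and the other eight olefins untouched.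

Step 4
Reactants: 5 (2R)-plastochromenol-8 acetate
Product: 6 plastochromenol-8, (2R)-2,7,8-trimethyl-2-[(3E,7E,11E,15E,19E,23E,27E)-4,8,12,16,20,24,28,32-octamethyltritriaconta-3,7,11,15,19,23,27,31-octaen-1-yl]-2H-chromen-6-ol
Conditions: K2CO3 (0.2 equiv), degassed MeOH/THF, 20 °C, Ar, dark
Reagents that add atoms: none
Why: Base-catalysed transesterification of the aryl acetate touches no bond at C2, so the (R) configuration is carried through, while exclusion of air and light guards the electron-rich chromenol against autoxidation and photochemical ring opening.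

**Compound list**

1 | 2,3-dimethylbenzene-1,4-diol | Cc1c(C)c(O)ccc1O | starting material
2 | 4-hydroxy-2,3-dimethylphenyl acetate | CC(=O)Oc1ccc(O)c(C)c1C | intermediate
3 | solanesol, (2E,6E,10E,14E,18E,22E,26E,30E)-3,7,11,15,19,23,27,31,35-nonamethylhexatriaconta-2,6,10,14,18,22,26,30,34-nonaen-1-ol | CC(C)=CCC/C(C)=C/CC/C(C)=C/CC/C(C)=C/CC/C(C)=C/CC/C(C)=C/CC/C(C)=C/CC/C(C)=C/CC/C(C)=C/CO | starting material
4 | 4-hydroxy-2,3-dimethyl-5-[(all-E)-solanesyl]phenyl acetate | CC(C)=CCC/C(C)=C/CC/C(C)=C/CC/C(C)=C/CC/C(C)=C/CC/C(C)=C/CC/C(C)=C/CC/C(C)=C/CC/C(C)=C/Cc1cc(OC(C)=O)c(C)c(C)c1O | intermediate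
5 | (2R)-plastochromenol-8 6-O-acetate | CC(C)=CCC/C(C)=C/CC/C(C)=C/CC/C(C)=C/CC/C(C)=C/CC/C(C)=C/CC/C(C)=C/CC/C(C)=C/CC[C@]1(C)C=Cc2cc(OC(C)=O)c(C)c(C)c2O1 | intermediate
6 | (2R)-plastochromenol-8 | CC(C)=CCC/C(C)=C/CC/C(C)=C/CC/C(C)=C/CC/C(C)=C/CC/C(C)=C/CC/C(C)=C/CC/C(C)=C/CC[C@]1(C)C=Cc2cc(O)c(C)c(C)c2O1 | target

**Step count.** Total: 4 steps. Longest linear sequence: 4 steps (1 → 2 → 4 → 5 → 6).

**Steps most likely to fail**

1. Step 3. The two substituents on the reacting olefin carbon are both alkyl, so enantiofacial discrimination in the oxypalladation may be incomplete, and 5-exo closure may compete. The fallback sets the stereocentre by a Pd(0) allylic etherification before the ring is closed, and closes the pyran by olefin metathesis; it sets out from 2 and 3 and returns at 5.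
   - Ortho-formylation of 2 (MgCl2, Et3N, paraformaldehyde, MeCN, reflux) should give (5-formyl-4-hydroxy-2,3-dimethylphenyl) acetate F1.
   - Solanesol 3 is converted (ClCO2Me, pyridine, CH2Cl2, 0 °C) into solanesyl methyl carbonate F2.
   - Pd-catalysed asymmetric allylic etherification of F1 with F2 (Pd2(dba)3·CHCl3, chiral DACH-phenyl bisphosphine ligand, CH2Cl2, 20 °C) should give the branched tertiary ether 5-formyl-2,3-dimethyl-4-{[(3R,6E,10E,14E,18E,22E,26E,30E)-3,7,11,15,19,23,27,31,35-nonamethylhexatriaconta-1,6,10,14,18,22,26,30,34-nonaen-3-yl]oxy}phenyl acetate F3. The ligand antipode is chosen by the established model for geranyl-type carbonates.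
   - Wittig methylenation (Ph3P=CH2, THF, −78 °C) gives the corresponding 5-vinyl aryl ether F4.
   - Ring-closing metathesis (second-generation Ru–NHC benzylidene catalyst, CH2Cl2, 40 °C, high dilution) should start at the styrene, close C3=C4 with the neighbouring vinyl group and deliver 5.

2. Step 2. Ionisation of the allylic alcohol may erode the E geometry at C2′=C3′, and the acid may push the product on to a chromane or cyclise the chain. The fallback replaces the cationic alkylation by an SN2 coupling of an aryl copper species, which keeps the olefin geometry; it sets out from 1 and 3 and returns at 4.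
   - 1 is protected (MOMCl, i-Pr2NEt, CH2Cl2) as 1,4-bis(methoxymethoxy)-2,3-dimethylbenzene F5.
   - 3 is converted (PBr3, Et2O, 0 °C) into solanesyl bromide F6.
   - Ortho-lithiation of F5 (n-BuLi, TMEDA, THF, 0 °C), transmetalation (CuBr·SMe2) and alkylation with F6 (−78 to 0 °C) should give 1,4-bis(methoxymethoxy)-2,3-dimethyl-5-[(all-E)-solanesyl]benzene F7.
   - Acetal cleavage (cat. HCl, MeOH/THF, 20 °C) gives plastoquinol-9 F8.
   - Acetylation (Ac2O, 1 equiv, pyridine, −20 °C) at the less hindered hydroxyl (flanked by H and methyl, not by methyl and the chain) gives 4.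

3. Step 1. Acylation of the second hydroxyl may run at a rate similar to the first, leaving a statistical mixture. The fallback sets out from 1 and returns at 2.
   - Exhaustive acetylation of 1 (Ac2O excess, pyridine, DMAP) gives 2,3-dimethyl-1,4-phenylene diacetate F9.
   - Cleavage of one ester with one equivalent of NaOMe (MeOH/THF, −20 °C) should stop at 2, because the phenoxide formed after the first cleavage deactivates the remaining ester.

**Further compounds**

F1 | step 3 | (5-formyl-4-hydroxy-2,3-dimethylphenyl) acetate | CC(=O)Oc1cc(C=O)c(O)c(C)c1C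
F2 | step 3 | solanesyl methyl carbonate | CC(C)=CCC/C(C)=C/CC/C(C)=C/CC/C(C)=C/CC/C(C)=C/CC/C(C)=C/CC/C(C)=C/CC/C(C)=C/CC/C(C)=C/COC(=O)OC
F3 | step 3 | 5-formyl-2,3-dimethyl-4-{[(3R,6E,10E,14E,18E,22E,26E,30E)-3,7,11,15,19,23,27,31,35-nonamethylhexatriaconta-1,6,10,14,18,22,26,30,34-nonaen-3-yl]oxy}phenyl acetate | CC(C)=CCC/C(C)=C/CC/C(C)=C/CC/C(C)=C/CC/C(C)=C/CC/C(C)=C/CC/C(C)=C/CC/C(C)=C/CC[C@](C)(C=C)Oc1c(C=O)cc(OC(C)=O)c(C)c1C
F4 | step 3 | 2,3-dimethyl-4-{[(3R,6E,10E,14E,18E,22E,26E,30E)-3,7,11,15,19,23,27,31,35-nonamethylhexatriaconta-1,6,10,14,18,22,26,30,34-nonaen-3-yl]oxy}-5-vinylphenyl acetate | CC(C)=CCC/C(C)=C/CC/C(C)=C/CC/C(C)=C/CC/C(C)=C/CC/C(C)=C/CC/C(C)=C/CC/C(C)=C/CC[C@](C)(C=C)Oc1c(C=C)cc(OC(C)=O)c(C)c1C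
F5 | step 2 | 1,4-bis(methoxymethoxy)-2,3-dimethylbenzene | COCOc1ccc(OCOC)c(C)c1C
F6 | step 2 | solanesyl bromide | CC(C)=CCC/C(C)=C/CC/C(C)=C/CC/C(C)=C/CC/C(C)=C/CC/C(C)=C/CC/C(C)=C/CC/C(C)=C/CC/C(C)=C/CBr
F7 | step 2 | 1,4-bis(methoxymethoxy)-2,3-dimethyl-5-[(all-E)-solanesyl]benzene | CC(C)=CCC/C(C)=C/CC/C(C)=C/CC/C(C)=C/CC/C(C)=C/CC/C(C)=C/CC/C(C)=C/CC/C(C)=C/CC/C(C)=C/Cc1cc(OCOC)c(C)c(C)c1OCOC
F8 | step 2 | plastoquinol-9, 2,3-dimethyl-5-[(all-E)-solanesyl]benzene-1,4-diol | CC(C)=CCC/C(C)=C/CC/C(C)=C/CC/C(C)=C/CC/C(C)=C/CC/C(C)=C/CC/C(C)=C/CC/C(C)=C/CC/C(C)=C/Cc1cc(O)c(C)c(C)c1O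
F9 | step 1 | 2,3-dimethyl-1,4-phenylene diacetate | CC(=O)Oc1ccc(OC(C)=O)c(C)c1C
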